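The benzene ring of the coumarin carries three contiguous substituents: the methoxy group on C7, the acyl group on C8 and the ring oxygen O1 on C8a. This ortho-hydroxyaryl ketone flanked by OMe is the signature of an aryne insertion into a carboxylic acid C–O bond, so the C8a–O1 and C8–C1' bonds are disconnected together. In one operation 3-methoxybenzyne takes up the intact, chiral-pool-derived (R)-2-senecioyloxy acid, delivering the whole side chain with its stereocentre onto the arene. The precursors are a commercial silyl aryl triflate and the O-senecioylated D-hydroxyisovaleric acid; the pyranone ring is then closed on the one free ortho carbon through an aryl propiolate.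

Key step: step 4

Assumption: 1 and 6 are bought as the single enantiomer and the single regioisomer. The side-chain carbons are called C1' (ketone) and C2' (stereocentre). C2' is R in 1, 2, 4, 5, 9, 11 and 12, because the priority order O > C=O > i-Pr > H holds throughout and no step breaks a bond at C2'.

Step 1
Reactants: 1 (R)-2-hydroxy-3-methylbutanoic acid
Product: 2 allyl (R)-2-hydroxy-3-methylbutanoate
Conditions: Cs2CO3 (0.55 equiv), allyl bromide (1.1 equiv), DMF, rt
Reagents that add atoms: allyl bromide, C=CCBr
Why: SN2 O-alkylation of the cesium carboxylate is selective for the carboxylate over the secondary hydroxyl and leaves C2' untouched, and the allyl ester is chosen because it can later be removed without hydrogen, hydroxide or strong acid, all of which would endanger the enoate.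

Step 2
Reactants: 2 allyl (R)-2-hydroxy-3-methylbutanoate; 3 3-methylbut-2-enoyl chloride
Product: 4 allyl (R)-3-methyl-2-[(3-methylbut-2-enoyl)oxy]butanoate
Conditions: pyridine (3 equiv), DMAP (cat.), CH2Cl2, 0 °C to rt
Reagents that add atoms: none
Why: DMAP-catalysed acylation with an acid chloride (nucleophilic acyl substitution) esterifies the hindered alcohol with retention because the C2'–O bond is not broken, and pyridine in place of a trialkylamine keeps vinylketene formation, and with it deconjugation of the enoate, low.

Step 3
Reactants: 4 allyl (R)-3-methyl-2-[(3-methylbut-2-enoyl)oxy]butanoate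
Product: 5 (R)-3-methyl-2-[(3-methylbut-2-enoyl)oxy]butanoic acid
Conditions: Pd(PPh3)4 (3 mol%), morpholine (2 equiv), THF, rt; dilute aq. KHSO4 wash
Reagents that add atoms: none
Why: Tsuji–Trost deallylation, in which zerovalent palladium ionises the allyl ester to a π-allyl complex that morpholine captures, frees the acid under neutral conditions that spare the senecioate ester, its alkene and the stereocentre.

Step 4
Reactants: 5 (R)-3-methyl-2-[(3-methylbut-2-enoyl)oxy]butanoic acid; 6 3-methoxy-2-(trimethylsilyl)phenyl trifluoromethanesulfonate
Product: 9 (R)-1-(2-hydroxy-6-methoxyphenyl)-3-methyl-1-oxobutan-2-yl 3-methylbut-2-enoate, via 3-methoxybenzyne 7 (not isolated), via ortho-cesiated aryl ester 8 (not isolated)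
Conditions: 6 (1.5 equiv), CsF (4 equiv), THF, sealed tube, 125 °C; aq. NH4Cl work-up
Reagents that add atoms: none
Why: Fluoride removes the silyl group of 6 and triflate departs to give 3-methoxybenzyne 7, while 5 is held as its cesium carboxylate, whose oxygen adds to the aryne carbon meta to the methoxy group (the future C8a) and so leaves the aryl anion 8 on the carbon next to OMe (the future C8). This anion attacks its own aryl ester carbonyl through a four-membered transition state and the acyl–O bond breaks, a net 1,3 O-to-C acyl shift that forms C8–C1' and releases the phenoxide of 9, which is protonated by the bifluoride formed at the outset or on work-up. The closest known reaction type is the insertion of arynes into the C–O bond of carboxylic acids to give ortho-hydroxyaryl ketones, an aryne sigma-insertion akin to an anionic Fries shift, and hot THF is used because heat in a solvent without acidic C–H bonds favours acyl transfer over protonation of the aryl anion. No ring is closed and no stereocentre is made; C2' is only carried through, since its C–H bond takes no part and enolisation of the product would have to build a crowded tetrasubstituted enolate beside a doubly ortho-substituted, phenoxide-deactivated ketone. Two selectivities are needed: regioselective O-addition, secured by the inductively withdrawing methoxy group, which distorts the aryne so that the remote carbon is the electrophilic one and the developing anion sits beside oxygen, and acyl transfer from the aryl ester and not from the senecioate, secured by proximity because the senecioate carbonyl could be reached only through a seven-membered transition state.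

Step 5
Reactants: 9 (R)-1-(2-hydroxy-6-methoxyphenyl)-3-methyl-1-oxobutan-2-yl 3-methylbut-2-enoate; 10 propiolic acid
Product: 11 3-methoxy-2-[(2R)-3-methyl-2-[(3-methylbut-2-enoyl)oxy]butanoyl]phenyl prop-2-ynoate
Conditions: DCC (1.5 equiv), DMAP (5 mol%), CH2Cl2, −20 to 0 °C
Reagents that add atoms: none
Why: Carbodiimide (Steglich-type) esterification acylates the phenol, the only free hydroxyl, and the cold, nearly neutral medium limits conjugate addition to the alkynoate and enolisation at C2'.

Step 6
Reactants: 11 3-methoxy-2-[(2R)-3-methyl-2-[(3-methylbut-2-enoyl)oxy]butanoyl]phenyl prop-2-ynoate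
Product: 12 (R)-1-(7-methoxy-2-oxo-2H-chromen-8-yl)-3-methyl-1-oxobutan-2-yl 3-methylbut-2-enoate
Conditions: [(t-Bu)2(2-biphenylyl)P]Au(NCMe)SbF6 (5 mol%), ClCH2CH2Cl, rt to 60 °C
Reagents that add atoms: none
Why: In this gold-catalysed intramolecular hydroarylation the cationic monovalent gold activates the alkynoate, and the only free ortho carbon, which lies para to the methoxy group, attacks the terminal alkyne carbon in a 6-endo-dig Friedel–Crafts-type closure, after which protodeauration gives the pyranone.

Compound list
1 | (R)-2-hydroxy-3-methylbutanoic acid | OC(=O)[C@H](O)C(C)C | starting material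
2 | allyl (R)-2-hydroxy-3-methylbutanoate | C=CCOC(=O)[C@H](O)C(C)C | intermediate
3 | 3-methylbut-2-enoyl chloride (senecioyl chloride) | CC(C)=CC(=O)Cl | starting material
4 | allyl (R)-3-methyl-2-[(3-methylbut-2-enoyl)oxy]butanoate | C=CCOC(=O)[C@H](OC(=O)C=C(C)C)C(C)C | intermediate
5 | (R)-3-methyl-2-[(3-methylbut-2-enoyl)oxy]butanoic acid | OC(=O)[C@H](OC(=O)C=C(C)C)C(C)C | intermediate
6 | 3-methoxy-2-(trimethylsilyl)phenyl trifluoromethanesulfonate | COc1cccc(OS(=O)(=O)C(F)(F)F)c1[Si](C)(C)C | starting material
7 | 3-methoxybenzyne (1-methoxy-2,3-didehydrobenzene; formed in the flask, not isolated) | COC1=CC=CC#C1 | intermediate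
8 | 2-cesio-3-methoxyphenyl (R)-3-methyl-2-[(3-methylbut-2-enoyl)oxy]butanoate (aryl anion as cesium salt; formed in the flask, not isolated) | COC1=CC=CC(OC(=O)[C@H](OC(=O)C=C(C)C)C(C)C)=[C-]1.[Cs+] | intermediate
9 | (R)-1-(2-hydroxy-6-methoxyphenyl)-3-methyl-1-oxobutan-2-yl 3-methylbut-2-enoate | COc1cccc(O)c1C(=O)[C@H](OC(=O)C=C(C)C)C(C)C | intermediate
10 | propiolic acid (prop-2-ynoic acid) | C#CC(=O)O | starting material
11 | 3-methoxy-2-[(2R)-3-methyl-2-[(3-methylbut-2-enoyl)oxy]butanoyl]phenyl prop-2-ynoate | COc1cccc(OC(=O)C#C)c1C(=O)[C@H](OC(=O)C=C(C)C)C(C)C | intermediate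
12 | (R)-1-(7-methoxy-2-oxo-2H-chromen-8-yl)-3-methyl-1-oxobutan-2-yl 3-methylbut-2-enoate | COc1ccc2ccc(=O)oc2c1C(=O)[C@H](OC(=O)C=C(C)C)C(C)C | target

Total step count: 6. Longest linear sequence: 6 steps (1 → 2 → 4 → 5 → 9 → 11 → 12); 3, 6 and 10 are purchased.

Steps most likely to fail

Step 4. Protonation of the aryl anion may outrun acyl transfer, so that the reaction stops at simple O-arylation. The prolonged hot, basic fluoride medium may also erode the configuration at C2', and the product phenoxide may be arylated by a second aryne. Fallback, setting out from 5: carbodiimide esterification (DCC, DMAP cat., CH2Cl2, 0 °C) with commercial 2-bromo-3-methoxyphenol (COc1cccc(O)c1Br) should give 2-bromo-3-methoxyphenyl (R)-3-methyl-2-[(3-methylbut-2-enoyl)oxy]butanoate F1. Bromine–lithium exchange with n-BuLi in THF at −100 °C should then generate 2-lithio-3-methoxyphenyl (R)-3-methyl-2-[(3-methylbut-2-enoyl)oxy]butanoate F2, the lithium counterpart of 8. F2 should undergo the same 1,3 O-to-C acyl shift as a halogen–metal-exchange-triggered anionic Fries rearrangement, far below the temperature at which C2' could enolise. Quenching with aq. NH4Cl returns to the route at 9.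

Step 6. The ring closure may stall because the C8 acyl group lowers the nucleophilicity of the arene and the ester prefers the conformer that holds the alkyne away from the ring; hydration or cleavage of the alkynoate may then take over. Fallback, setting out from 9: the C4a–C4 bond is made first. Magnesium-phenoxide-directed ortho-formylation (MgCl2, Et3N, paraformaldehyde, MeCN, reflux) can only reach the free ortho carbon and should give (R)-1-(3-formyl-2-hydroxy-6-methoxyphenyl)-3-methyl-1-oxobutan-2-yl 3-methylbut-2-enoate F4. Wittig olefination with Ph3P=CHCO2Et in refluxing N,N-diethylaniline should give ethyl (Z)-3-[2-hydroxy-4-methoxy-3-[(2R)-3-methyl-2-[(3-methylbut-2-enoyl)oxy]butanoyl]phenyl]prop-2-enoate F5 (the E isomer equilibrates under these conditions). F5 lactonises onto the phenol with loss of ethanol and arrives at 12.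

Step 5. Acylation of the hydrogen-bonded, flanked phenol may be slower than conjugate addition of the phenol to the activated alkynoate and oligomerisation of propiolic acid. Fallback, setting out from 9: the three-carbon unit is brought in with its β-carbon capped. Esterification with commercial 3-(trimethylsilyl)prop-2-ynoic acid (C[Si](C)(C)C#CC(=O)O; DCC, CH2Cl2, 0 °C) should give 3-methoxy-2-[(2R)-3-methyl-2-[(3-methylbut-2-enoyl)oxy]butanoyl]phenyl 3-(trimethylsilyl)prop-2-ynoate F3, in which the silyl group blocks Michael addition. Buffered protodesilylation (TBAF, AcOH, THF, −20 °C) then rejoins the route at 11.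

Further compounds
F1 | step 4 | 2-bromo-3-methoxyphenyl (R)-3-methyl-2-[(3-methylbut-2-enoyl)oxy]butanoate | COc1cccc(OC(=O)[C@H](OC(=O)C=C(C)C)C(C)C)c1Br
F2 | step 4 | 2-lithio-3-methoxyphenyl (R)-3-methyl-2-[(3-methylbut-2-enoyl)oxy]butanoate | COc1cccc(OC(=O)[C@H](OC(=O)C=C(C)C)C(C)C)c1[Li]
F3 | step 5 | 3-methoxy-2-[(2R)-3-methyl-2-[(3-methylbut-2-enoyl)oxy]butanoyl]phenyl 3-(trimethylsilyl)prop-2-ynoate | COc1cccc(OC(=O)C#C[Si](C)(C)C)c1C(=O)[C@H](OC(=O)C=C(C)C)C(C)C
F4 | step 6 | (R)-1-(3-formyl-2-hydroxy-6-methoxyphenyl)-3-methyl-1-oxobutan-2-yl 3-methylbut-2-enoate | COc1ccc(C=O)c(O)c1C(=O)[C@H](OC(=O)C=C(C)C)C(C)C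
F5 | step 6 | ethyl (Z)-3-[2-hydroxy-4-methoxy-3-[(2R)-3-methyl-2-[(3-methylbut-2-enoyl)oxy]butanoyl]phenyl]prop-2-enoate | CCOC(=O)/C=C\c1ccc(OC)c(C(=O)[C@H](OC(=O)C=C(C)C)C(C)C)c1O
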